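The beta run at 25 °C has 30.7 % of its substrate as target by 2.50 h, while the eta run at −10 °C still reads 0 % at 15.0 h. I start from these two runs.

| setting | delta | beta | eta | spring | autumn | dusk |
|---|---|---|---|---|---|---|
| substrate | 0.44 M | 0.44 M | 0.22 M | 0.44 M | 0.44 M | 0.44 M |
| coupling partner | 0.29 M | 0.66 M | 0.44 M | 0.440 M | 0.440 M | 0.440 M |
| precatalyst | 66 mM | 66 mM | 66 mM | 66 mM | 66 mM | 66 mM |
| temperature | −10 °C | 25 °C | −10 °C | 25 °C | −5 °C | 55 °C |
| remark | run made earlier | run made earlier | run made earlier |  |  |  |
| time |  |  |  | 8.0 h | 8.0 h | 8.0 h |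

- delta (time / h: target / %): 8.00: 0; 15.0: 1.7; 30.0: 2.4; 60.0: 3.7
- beta (time / h: target / %): 2.50: 30.7; 5.00: 57.7; 8.00: 73.2; 10.0: 77.1
- eta (time / h: target / %): 15.0: 0; 30.0: 2.8; 50.0: 11.6; 60.0: 14.0

(standard deviation of a reading: 1 percentage point)

- the best flask by amount of target, in percent of the substrate charged; "all alike" if 1.5 percentage points covers them all (spring / autumn / dusk / all alike)
- amount of target at the end, in percent of the substrate charged, spring
- amount of target at the end, in percent of the substrate charged, autumn
- amount of target at the end, in percent of the substrate charged, dusk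

- the numbers in the tables scatter with a standard deviation of 1 percentage point

For spring, autumn and dusk, [coupling partner] over [substrate] at the start gives 100 %. I call this the partner ceiling: the target a flask can hold, in percent of the substrate charged, if each target costs one coupling partner. It is a limiting-reagent reckoning of my own, and it says where a flask must stop at the latest; the ladder of times says how far it gets.

I take the rungs quickest first. Beta's first pace, scaled down on my own assumption to the smaller partner charge of spring, reaches the ceiling in 12.2 h, which is longer than the asked 8.0 h. So I put spring below 65.5 %, and I expect it lower still, since beta's gains shrink between its later readings. The next rung is the cold lag: the eta run still reads 0 % of target at 15.0 h, later than the asked time, and the delta run reads 0 % at 8.00 h, so I expect autumn at −5 °C to be still in its lag. The last rung I take is eta's late gain, which at its own pace needs 268 h to cover 100 % of its substrate, longer than the 12.2 h of the first rung. Dusk at 55 °C is hotter than any run, so I hold it to the ceiling and nothing tighter.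

The forecast names dusk as best, with 50 % for spring, 1 % for autumn and 80 % for dusk, and it warns that “catalyst death or side reactions are untested at that temperature”.

The flasks give 49.1 % for spring, 0.253 % for autumn and 33.7 % for dusk, so spring is best.

    substrate + free catalyst → catalyst intermediate A (k = 680 L mol⁻¹ h⁻¹, Ea = 48.0 kJ mol⁻¹)
    coupling partner + catalyst intermediate A ⇌ catalyst intermediate B (K = 0.950 L mol⁻¹, k = 47.0 L mol⁻¹ h⁻¹, Ea = 68.0 kJ mol⁻¹, ΔH = −9.00 kJ mol⁻¹)
    catalyst intermediate B → by-product + catalyst intermediate C (k = 5.80 h⁻¹, Ea = 80.0 kJ mol⁻¹)
    catalyst intermediate C → catalyst intermediate D (k = 4.50 h⁻¹, Ea = 82.0 kJ mol⁻¹)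
    catalyst intermediate D → free catalyst + target (k = 15.0 h⁻¹, Ea = 89.0 kJ mol⁻¹)
    coupling partner + precatalyst → free catalyst + spent reagent (k = 8.90 L mol⁻¹ h⁻¹, Ea = 67.0 kJ mol⁻¹)
    catalyst intermediate D → spent catalyst (k = 0.390 h⁻¹, Ea = 93.0 kJ mol⁻¹)
    coupling partner → decomposed reagent (k = 0.110 h⁻¹, Ea = 98.0 kJ mol⁻¹)
    (constants at 25 °C)

Dusk ends with coupling partner at 0 % of its charge, and decomposed reagent holds 0.221 M, half of that charge. Dusk has filled 33.7 % of its partner ceiling of 100 %. Spring, left for 80.0 h, also comes to coupling partner at 0 %, and there the target fills 53.9 % of the same ceiling.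

The readings stem from a simulated flask for an exercise; scatter was added.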